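**Retrosynthetic overview**

- The target is the diaryl ether of two 4-methoxythymol units. Ring A (2-isopropyl-4-methoxy-5-methylphenoxy) is carried in intact from thymol; ring B (the phenol ring) is built last from a four-membered ring.
- Feature used: in ring B the C–OH and C–OMe carbons are para. Going round from C–OMe, one arc holds C–CH3 then C–OAr, the other C–H then C–iPr. A 4-alkenyl-4-oxycyclobut-2-enone has this map: C1(=O) → C–OMe, C2 → C–CH3, C3 → C–OAr, C4 (carbinol) → C–OH, internal alkene C → C–iPr, alkene CH2 → ring C–H.
- Disconnections: (a) O-methylation and acetal removal at the end; (b) the ring B bond between the C–OMe carbon and the ring CH, by thermal 4π opening and 6π closure of the cyclobutenone; (c) the carbinol C–alkenyl bond, by adding 3-methylbut-1-en-2-yllithium (Shapiro, from 3-methylbutan-2-one) to a 3-aryloxy-4-methylcyclobutenedione; (d) the hindered Ar–O–C bond, by addition–elimination of 4-methoxythymol on 3-chloro-4-methylcyclobutenedione made from dimethyl squarate.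
- Ring order: ring A and the cyclobutene ring are bought; ring B is the only ring formed, in the key step, where the four-membered ring is consumed.

Key step: step 10

Assumption: the cyclobutenone intermediates that carry a carbinol stereocentre are made and used as racemates, since this centre is lost or becomes an aromatic carbon and the target is achiral; 2,4,6-triisopropylbenzenesulfonohydrazide is taken as a purchased reagent.

**Route**

Step 1
Reactants: 1 dimethyl squarate (3,4-dimethoxycyclobut-3-ene-1,2-dione)
Product: 3 3-methoxy-4-methylcyclobut-3-ene-1,2-dione, via hydroxycyclobutenone 2 (not isolated)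
Conditions: MeLi (1.05 equiv), THF, −78 °C; 1 M HCl; then conc. HCl (cat.), CH2Cl2, rt
Reagents that add atoms: methyllithium, [Li]C
Why: 1,2-addition of the organolithium to one of the two equivalent squarate carbonyls, then acid-catalysed allylic transposition of the carbinol (ionisation, water capture at the methoxy-bearing carbon, loss of methanol), is the standard squarate route to 3-alkoxy-4-alkylcyclobutenediones; the racemic carbinol centre of 2 is destroyed in the same step.

Step 2
Reactants: 3 3-methoxy-4-methylcyclobut-3-ene-1,2-dione
Product: 4 3-hydroxy-4-methylcyclobut-3-ene-1,2-dione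
Conditions: 6 M HCl, THF, rt; evaporate
Reagents that add atoms: water, O
Why: acid hydrolysis of the vinylogous ester by addition–elimination of water should give the strongly acidic vinylogous acid, as in the preparation of semisquaric acids.

Step 3
Reactants: 4 3-hydroxy-4-methylcyclobut-3-ene-1,2-dione
Product: 5 3-chloro-4-methylcyclobut-3-ene-1,2-dione
Conditions: (COCl)2 (1.2 equiv), DMF (cat.), CH2Cl2, 0 °C to rt
Reagents that add atoms: oxalyl chloride, ClC(=O)C(=O)Cl
Why: Vilsmeier-type activation turns the vinylogous carboxylic acid into its vinylogous acid chloride, the same reaction type that gives squaric acid chlorides.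

Step 4
Reactants: 6 thymol (2-isopropyl-5-methylphenol)
Product: 7 4-bromo-2-isopropyl-5-methylphenol
Conditions: NBS (1.0 equiv), MeCN, 0 °C to rt
Reagents that add atoms: N-bromosuccinimide, O=C1CCC(=O)N1Br
Why: electrophilic aromatic bromination, in which the hydroxyl directs to its free para position, less hindered than the remaining ortho position.

Step 5
Reactants: 7 4-bromo-2-isopropyl-5-methylphenol
Product: 8 2-isopropyl-4-methoxy-5-methylphenol (4-methoxythymol)
Conditions: NaOMe (25% in MeOH, 5 equiv), CuI (10 mol%), DMF, 110 °C; then 1 M HCl
Reagents that add atoms: sodium methoxide, [Na+].[O-]C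
Why: copper-catalysed Ullmann-type methoxylation of an aryl bromide, a known reaction of bromophenols, run with excess methoxide so that the phenol is carried as its sodium salt and released on acidification.

Step 6
Reactants: 8 2-isopropyl-4-methoxy-5-methylphenol; 5 3-chloro-4-methylcyclobut-3-ene-1,2-dione
Product: 9 3-(2-isopropyl-4-methoxy-5-methylphenoxy)-4-methylcyclobut-3-ene-1,2-dione
Conditions: iPr2NEt (1.1 equiv), CH2Cl2, −20 °C to rt, anhydrous
Reagents that add atoms: none
Why: addition–elimination (vinylogous acyl substitution) of the phenol oxygen at the chlorine-bearing ring carbon, as in the esterification of squaric acid chlorides; chloride is the only leaving group, so a single aryl vinylogous ester should form and the hindered C–O–Ar bond is made without a metal.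

Step 7
Reactants: 10 3-methylbutan-2-one
Product: 11 (E)-N'-(3-methylbutan-2-ylidene)-2,4,6-triisopropylbenzenesulfonohydrazide (trisylhydrazone)
Conditions: 2,4,6-triisopropylbenzenesulfonohydrazide (1.0 equiv), conc. HCl (cat.), MeOH, rt; crystallise
Reagents that add atoms: 2,4,6-triisopropylbenzenesulfonohydrazide, NNS(=O)(=O)c1c(C(C)C)cc(C(C)C)cc1C(C)C
Why: acid-catalysed hydrazone condensation; the sulfonamide nitrogen is expected anti to the isopropyl group (E), the geometry that directs the later deprotonation to the methyl group.

Step 8
Reactants: 11 trisylhydrazone of 3-methylbutan-2-one; 9 3-(2-isopropyl-4-methoxy-5-methylphenoxy)-4-methylcyclobut-3-ene-1,2-dione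
Product: 13 4-hydroxy-3-(2-isopropyl-4-methoxy-5-methylphenoxy)-2-methyl-4-(3-methylbut-1-en-2-yl)cyclobut-2-en-1-one (racemic), via alkenyllithium 12 (not isolated)
Conditions: 11 (1.2 equiv), n-BuLi (1.95 equiv per 11), THF, −78 to 0 °C until N2 evolution stops; then 9, THF, −78 °C; sat. aq NH4Cl at −78 °C
Reagents that add atoms: none
Why: Shapiro reaction (the dianion formed at the methyl group loses sulfinate and N2 to give the 1,1-disubstituted alkenyllithium), then 1,2-addition to the ketone-like carbonyl next to the aryloxy carbon, the other carbonyl being deactivated as a vinylogous ester, which is the known regiochemistry for 3-alkoxy-4-alkylcyclobutenediones; the new carbinol centre forms as a racemate and is erased in step 10.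

Step 9
Reactants: 13 4-hydroxy-3-(2-isopropyl-4-methoxy-5-methylphenoxy)-2-methyl-4-(3-methylbut-1-en-2-yl)cyclobut-2-en-1-one
Product: 14 3-(2-isopropyl-4-methoxy-5-methylphenoxy)-4-(methoxymethoxy)-2-methyl-4-(3-methylbut-1-en-2-yl)cyclobut-2-en-1-one (racemic)
Conditions: MOMCl (3 equiv), iPr2NEt (4 equiv), Bu4NI (cat.), CH2Cl2, 0 °C to rt
Reagents that add atoms: chloromethyl methyl ether, COCCl
Why: O-alkylation of the tertiary alcohol with the reactive α-chloro ether (iodide-assisted, oxocarbenium-like) under a non-nucleophilic amine base, run well below the temperature at which the cyclobutenone opens.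

Step 10
Reactants: 14 3-(2-isopropyl-4-methoxy-5-methylphenoxy)-4-(methoxymethoxy)-2-methyl-4-(3-methylbut-1-en-2-yl)cyclobut-2-en-1-one
Product: 17 5-isopropyl-3-(2-isopropyl-4-methoxy-5-methylphenoxy)-4-(methoxymethoxy)-2-methylphenol, via dienylketene 15 (not isolated), via cyclohexadienone 16 (not isolated)
Conditions: degassed toluene (0.02 M), 110 °C, Ar
Reagents that add atoms: none
Why: Moore rearrangement (thermal ring expansion of a 4-alkenyl-4-alkoxycyclobutenone, the known route to hydroquinone monoethers): conrotatory 4π opening of the C1–C4 bond of 14 gives dienylketene 15, in which the methoxymethoxy group has rotated outward and the 3-methylbut-1-en-2-yl group inward. Disrotatory 6π electrocyclisation then joins the ketene carbon to the terminal CH2 of the alkene, closing the six-membered carbocycle (ring B) as cyclohexa-2,4-dienone 16, and enolisation of its CH2–C=O unit gives phenol 17. No stereocentre is formed, and the racemic carbinol carbon of 14 becomes an aromatic carbon. The selectivity needed is the sense of rotation at the carbinol carbon, secured by the oxygen donor there, which prefers the outward position and so places the alkenyl group next to the ketene; the substituent order round ring B is already fixed by the constitution of 14 (C=O carbon next to C–CH3, carbinol carbon next to C–OAr). The ketene oxygen ends as the only free hydroxyl while the carbinol oxygen stays protected, so the two ring B oxygens are differentiated for the last two steps. Dilute, oxygen-free conditions should suppress ketene dimerisation and oxidation of the electron-rich phenol.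

Step 11
Reactants: 17 5-isopropyl-3-(2-isopropyl-4-methoxy-5-methylphenoxy)-4-(methoxymethoxy)-2-methylphenol
Product: 18 1-isopropyl-3-(2-isopropyl-4-methoxy-5-methylphenoxy)-5-methoxy-2-(methoxymethoxy)-4-methylbenzene
Conditions: MeI (2 equiv), K2CO3 (2 equiv), acetone, 56 °C
Reagents that add atoms: iodomethane, CI
Why: Williamson etherification of the unhindered phenol (flanked by CH3 and H); the acetal and the diaryl ether are stable to carbonate base.

Step 12
Reactants: 18 1-isopropyl-3-(2-isopropyl-4-methoxy-5-methylphenoxy)-5-methoxy-2-(methoxymethoxy)-4-methylbenzene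
Product: 19 6-isopropyl-2-(2-isopropyl-4-methoxy-5-methylphenoxy)-4-methoxy-3-methylphenol (target, CNP0271085.0)
Conditions: conc. HCl (cat.), MeOH, 50 °C
Reagents that add atoms: none
Why: acid-catalysed acetal cleavage (transacetalisation to dimethoxymethane) frees the hindered phenol, while the aryl methyl ethers and the diaryl ether are stable to dilute acid.

**Compound list**

1 | dimethyl squarate (3,4-dimethoxycyclobut-3-ene-1,2-dione) | COC1=C(OC)C(=O)C1=O | starting material
2 | 4-hydroxy-2,3-dimethoxy-4-methylcyclobut-2-en-1-one (racemic) | COC1=C(OC)C(C)(O)C1=O | intermediate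
3 | 3-methoxy-4-methylcyclobut-3-ene-1,2-dione | COC1=C(C)C(=O)C1=O | intermediate
4 | 3-hydroxy-4-methylcyclobut-3-ene-1,2-dione | OC1=C(C)C(=O)C1=O | intermediate
5 | 3-chloro-4-methylcyclobut-3-ene-1,2-dione | ClC1=C(C)C(=O)C1=O | intermediate
6 | thymol (2-isopropyl-5-methylphenol) | Cc1ccc(C(C)C)c(O)c1 | starting material
7 | 4-bromo-2-isopropyl-5-methylphenol | Cc1cc(O)c(C(C)C)cc1Br | intermediate
8 | 2-isopropyl-4-methoxy-5-methylphenol (4-methoxythymol) | COc1cc(C(C)C)c(O)cc1C | intermediate
9 | 3-(2-isopropyl-4-methoxy-5-methylphenoxy)-4-methylcyclobut-3-ene-1,2-dione | COc1cc(C(C)C)c(OC2=C(C)C(=O)C2=O)cc1C | intermediate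
10 | 3-methylbutan-2-one | CC(=O)C(C)C | starting material
11 | (E)-N'-(3-methylbutan-2-ylidene)-2,4,6-triisopropylbenzenesulfonohydrazide | CC(C)/C(C)=N/NS(=O)(=O)c1c(C(C)C)cc(C(C)C)cc1C(C)C | intermediate
12 | (3-methylbut-1-en-2-yl)lithium | [Li]C(=C)C(C)C | intermediate
13 | 4-hydroxy-3-(2-isopropyl-4-methoxy-5-methylphenoxy)-2-methyl-4-(3-methylbut-1-en-2-yl)cyclobut-2-en-1-one (racemic) | OC1(C(=C)C(C)C)C(=O)C(C)=C1Oc1cc(C)c(OC)cc1C(C)C | intermediate
14 | 3-(2-isopropyl-4-methoxy-5-methylphenoxy)-4-(methoxymethoxy)-2-methyl-4-(3-methylbut-1-en-2-yl)cyclobut-2-en-1-one (racemic) | COCOC1(C(=C)C(C)C)C(=O)C(C)=C1Oc1cc(C)c(OC)cc1C(C)C | intermediate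
15 | (3Z)-5-isopropyl-3-(2-isopropyl-4-methoxy-5-methylphenoxy)-4-(methoxymethoxy)-2-methylhexa-1,3,5-trien-1-one | O=C=C(C)/C(Oc1cc(C)c(OC)cc1C(C)C)=C(OCOC)\C(=C)C(C)C | intermediate
16 | 5-isopropyl-3-(2-isopropyl-4-methoxy-5-methylphenoxy)-4-(methoxymethoxy)-2-methylcyclohexa-2,4-dien-1-one | O=C1CC(C(C)C)=C(OCOC)C(Oc2cc(C)c(OC)cc2C(C)C)=C1C | intermediate
17 | 5-isopropyl-3-(2-isopropyl-4-methoxy-5-methylphenoxy)-4-(methoxymethoxy)-2-methylphenol | Oc1cc(C(C)C)c(OCOC)c(Oc2cc(C)c(OC)cc2C(C)C)c1C | intermediate
18 | 1-isopropyl-3-(2-isopropyl-4-methoxy-5-methylphenoxy)-5-methoxy-2-(methoxymethoxy)-4-methylbenzene | COc1cc(C(C)C)c(OCOC)c(Oc2cc(C)c(OC)cc2C(C)C)c1C | intermediate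
19 | 6-isopropyl-2-(2-isopropyl-4-methoxy-5-methylphenoxy)-4-methoxy-3-methylphenol | COc1cc(C(C)C)c(Oc2c(C)c(OC)cc(C(C)C)c2O)cc1C | target

**Step count**

Total: 12 steps. Longest linear sequence: 9 steps (1, 2, 3, 6, 8, 9, 10, 11, 12, from dimethyl squarate).

**Steps most likely to fail, with fallbacks**

Step 10. The thermal cascade may not run cleanly with the alkylated carbinol: the acetal may be lost at the temperature needed for ring opening, the dienylketene may be consumed by dimerisation or by adventitious nucleophiles before it closes, and the electron-rich product may oxidise. The fallback sets out from 13 and gives up protecting-group differentiation of the two oxygens in favour of steric differentiation. Carbinol 13 itself is heated in degassed toluene at 110 °C, the parent hydroxy form of the same ring expansion, which should give the hydroquinone 5-isopropyl-3-(2-isopropyl-4-methoxy-5-methylphenoxy)-2-methylbenzene-1,4-diol F1. Kept under argon, F1 is mono-methylated (MeI 1.0 equiv, K2CO3, acetone, rt) at the hydroxyl between C–CH3 and C–H, which is far more accessible than the one between the isopropyl and aryloxy groups. The fallback comes back to the route at 19, so steps 9, 11 and 12 are not needed.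

Step 8. The alkenyllithium may attack the vinylogous-ester carbonyl, displace the aryloxide by conjugate addition–elimination, or deprotonate the ring methyl group, so that the carbinol forms with the wrong connectivity or not at all. The fallback sets out from 8 and makes the diaryl ether by C–O cross-coupling on a finished ring B instead of building ring B. Bromination of 8 (NBS, CH2Cl2, −20 °C) at the only free position ortho to the hydroxyl should give 2-bromo-6-isopropyl-4-methoxy-3-methylphenol F2. Protection (MOMCl, iPr2NEt, CH2Cl2) gives 3-bromo-1-isopropyl-5-methoxy-2-(methoxymethoxy)-4-methylbenzene F3. Ullmann diaryl ether coupling of F3 with a second equivalent of 8 (CuI, picolinic acid, K3PO4, DMSO, 100 °C) then comes back to the route at 18, before step 12.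

Step 6. Hydrolysis of the chloride or of the aryl vinylogous ester by traces of water, or base-induced decomposition of the chlorodione through its acidic ring methyl group, may compete with O-acylation of the hindered phenol. The fallback sets out from 8 and reverses the order in which the aryloxy and methyl groups are put on the four-membered ring. Phenol 8 is treated with 3,4-dichlorocyclobut-3-ene-1,2-dione (1 equiv, iPr2NEt, CH2Cl2, −78 °C), an electrophile without an acidic methyl group, to give 3-chloro-4-(2-isopropyl-4-methoxy-5-methylphenoxy)cyclobut-3-ene-1,2-dione F4. Stille methylation of the remaining vinylogous acid chloride (Me4Sn, PdCl2(PPh3)2 cat., CuI cat., DMF, 50 °C) comes back to the route at 9, so steps 1 to 3 are not needed.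

**Further compounds**

F1 | step 10 | 5-isopropyl-3-(2-isopropyl-4-methoxy-5-methylphenoxy)-2-methylbenzene-1,4-diol | COc1cc(C(C)C)c(Oc2c(C)c(O)cc(C(C)C)c2O)cc1C
F2 | step 8 | 2-bromo-6-isopropyl-4-methoxy-3-methylphenol | COc1cc(C(C)C)c(O)c(Br)c1C
F3 | step 8 | 3-bromo-1-isopropyl-5-methoxy-2-(methoxymethoxy)-4-methylbenzene | COCOc1c(Br)c(C)c(OC)cc1C(C)C
F4 | step 6 | 3-chloro-4-(2-isopropyl-4-methoxy-5-methylphenoxy)cyclobut-3-ene-1,2-dione | COc1cc(C(C)C)c(OC2=C(Cl)C(=O)C2=O)cc1C
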